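(The readings come from a simulation on assumed constants, and the scatter is random.)

Begin with the count for one turn of the catalyst. Partner joins free catalyst to give catalyst intermediate A, and one substrate passes through to one target. The released group freed on the way may be taken by one scavenger, be held by substrate as idle adduct, which counts as reacted, or stay free.

| setting | green | ochre | beta | delta | zeta |
|---|---|---|---|---|---|
| substrate | 0.50 M | 0.50 M | 0.50 M | 0.50 M | 0.50 M |
| partner | 0.60 M | 0.60 M | 0.600 M | 0.600 M | 0.600 M |
| scavenger | 0.69 M | 1.3 M | 0.500 M | 0.750 M | 1.10 M |
| free catalyst | 1 mM | 1 mM | 1.0 mM | 1.0 mM | 1.0 mM |
| remark | run made earlier | run made earlier |  |  |  |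
| time |  |  | 12 min | 12 min | 12 min |

| run | time / min | substrate / % | target / % |
|---|---|---|---|
| green | 1.00 | 76 | 8 |
| green | 3.00 | 52 | 37 |
| green | 5.00 | 35 | 60 |
| green | 8.00 | 18 | 83 |
| ochre | 1.00 | 81 | 13 |
| ochre | 3.00 | 57 | 43 |
| ochre | 5.00 | 35 | 59 |
| ochre | 8.00 | 14 | 83 |

(each reading ± 2 percentage points)

- for released group the idle adduct is counted in
- what was read earlier has a scatter of 2 percentage points, one standard deviation
- reactions considered so far: partner + free catalyst -> catalyst intermediate A; substrate + catalyst intermediate A <-> catalyst intermediate B; catalyst intermediate B <-> catalyst intermediate C; catalyst intermediate C <-> released group + catalyst intermediate D; catalyst intermediate D -> free catalyst + target; substrate + released group <-> idle adduct; scavenger + released group -> scavenged by-product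
- what has gone from substrate into another species counts as reacted, even if it can come back

1. part of the substrate that has reacted at the end, beta
2. part of the substrate that has reacted at the end, delta
3. part of the substrate that has reacted at the end, zeta
4. what raising the concentration of scavenger from its lowest to its highest value here does to the part of the substrate that has reacted (changes below 5 percentage points count as none) (it rises / it falls / no change)

Complete conversion thus uses up 0.500 M of partner, the one-to-one demand, and partner charged below it is the limiting reagent. Scavenger is no part of this demand, for the turn as written contains no step that uses it. Partner covers this demand 1.20 times in beta, delta and zeta, so the ceiling in these flasks is the whole charge of substrate.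

A ceiling says nothing of time, however. Green's last interval reads as a first-order constant of 0.222 min⁻¹, which leaves 7.42 % of substrate at 12 min. That looks pessimistic, because ochre's constant climbs from 0.176 min⁻¹ in its first interval to 0.305 min⁻¹ in its last, so substrate is read as falling faster than first order as it thins. Ochre's last constant, held unchanged, gives 95.9 % reacted, and this is the reckoning for delta and zeta.

Beta raises the remaining objection, since its scavenger has no excess. Its balance, however, leaves at least 0.0206 M of scavenger at that conversion, so any shortage touches the last stretch, and released group held as idle adduct still counts as reacted. Beta is therefore put below 95.9 % by less than 5 percentage points, which makes the trend no change.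

The forecast, lower for beta than this reckoning and differing on the trend, gives 87 %, 93 % and 95 %, so that it rises, on the ground that “Released group then builds up and drives the release step backward, slowing turnover.”

The flasks give 97.2 %, 97.8 % and 98.3 %: no change, with a change of 1.1 points.

    partner + free catalyst → catalyst intermediate A (k = 81.0 M⁻¹ s⁻¹)
    substrate + catalyst intermediate A ⇌ catalyst intermediate B (K = 33.0 M⁻¹, k = 18.0 M⁻¹ s⁻¹)
    catalyst intermediate B ⇌ catalyst intermediate C (K = 0.370, k = 6.30 s⁻¹)
    catalyst intermediate C ⇌ released group + catalyst intermediate D (K = 26.0 M, k = 6.30 s⁻¹)
    catalyst intermediate D → free catalyst + target (k = 190 s⁻¹)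
    substrate + released group ⇌ idle adduct, settled at all times (K = 280 M⁻¹)
    scavenger + released group → scavenged by-product (k = 1.90 M⁻¹ s⁻¹)

A neighbour of zeta, charged with 0.36 M of partner, stands below the one-to-one demand, and its ratio of partner to demand is 72.0 %. Here partner is the limiting reagent. At 12.0 min this flask has reacted 72.0 % of its substrate, and its target stands at 72.0 %. Partner is gone, at 0 % of its charge, and 28 % of the substrate remains unbound beside 100 % of the catalyst as free catalyst.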